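**Retrosynthetic overview**

1. (2S,2''S)-3',3'''-Binaringenin 11 ⇒ hexabenzyl ether 10 (six O-debenzylations) ⇒ flat hexa-O-benzyl-3',3'''-biapigenin 8; both C2 stereocentres come from a two-fold catalytic asymmetric hydrogenation of the two γ-pyrone rings C, followed by C4 re-oxidation.
2. 8 ⇒ biaryl diester 6 plus two molecules of fluoro ketone 3, by cutting in each half the aryl ether bond O1–C8a and the bond C2–C3 (one-pot double Claisen condensation/double SNAr).
3. Enabling feature: in ring A, C8a is ortho to C4a (which carries the C4 carbonyl) and meta to the C5 and C7 oxygens, while O1 and the C4 oxygen are 1,3-related through C2–C3–C4. At the flavone oxidation level this is a 1,3-diketonate whose oxygen (future O1) displaces a fluoride placed on C8a, and the pyrone formed, unlike a flavanone, is stable to base.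
4. 6 ⇐ Ni-catalysed homocoupling (C3'–C3''' bond) of bromo ester 5; 3 ⇐ C-acetylation and benzylation of 5-fluororesorcinol 1.
5. Ring order: rings A and B are bought as benzenes, the B–B biaryl bond is made first, both rings C are closed together in the key step and are reduced to the (S)-dihydropyranones afterwards.

Key step: step 5

Assumption: the (R,R)-configured NHC ligand is taken to deliver the (2S) centres in step 6; the sense is checked on a monomeric model flavone and the (S,S)-ligand is used if it is the opposite.

**Route**

Step 1
Reactants: 1 5-fluororesorcinol (5-fluorobenzene-1,3-diol)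
Product: 2 1-(2-fluoro-4,6-dihydroxyphenyl)ethan-1-one
Conditions: AcOH, ZnCl2, 130 °C
Reagents that add atoms: acetic acid, CC(=O)O
Why: Nencki-type Friedel–Crafts C-acylation of a resorcinol should go to the ring position ortho to one hydroxyl and para to the other (here the one next to fluorine) rather than between the two hydroxyls, as with resorcinol and orcinol, and no stereocentre is formed.

Step 2
Reactants: 2 1-(2-fluoro-4,6-dihydroxyphenyl)ethan-1-one
Product: 3 1-[2,4-bis(benzyloxy)-6-fluorophenyl]ethan-1-one
Conditions: BnBr, K2CO3, DMF, 60 °C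
Reagents that add atoms: benzyl bromide, BrCc1ccccc1
Why: Williamson ether synthesis on both phenoxides (the hydrogen-bonded ortho hydroxyl needs the warm DMF), while the aryl fluoride, deactivated in the phenoxide form, should not be displaced.

Step 3
Reactants: 4 methyl 3-bromo-4-hydroxybenzoate
Product: 5 methyl 4-(benzyloxy)-3-bromobenzoate
Conditions: BnBr, K2CO3, DMF, 25 °C
Reagents that add atoms: benzyl bromide, BrCc1ccccc1
Why: Williamson ether synthesis of an acidic para-acyl phenol with benzyl bromide, which leaves the ester and the aryl bromide untouched.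

Step 4
Reactants: 5 methyl 4-(benzyloxy)-3-bromobenzoate (2 equiv)
Product: 6 dimethyl 6,6'-bis(benzyloxy)-[1,1'-biphenyl]-3,3'-dicarboxylate
Conditions: NiCl2(PPh3)2 (cat.), PPh3, Zn, Et4NI, THF, 60 °C
Reagents that add atoms: none
Why: Nickel-catalysed reductive homocoupling of an aryl bromide (Ullmann-type), in which zerovalent nickel formed by zinc inserts into the C–Br bond and joins the two carbons ortho to the benzyloxy groups (future C3'–C3'''), a process that tolerates esters and benzyl ethers.

Step 5
Reactants: 6 dimethyl 6,6'-bis(benzyloxy)-[1,1'-biphenyl]-3,3'-dicarboxylate (1 equiv) and 3 1-[2,4-bis(benzyloxy)-6-fluorophenyl]ethan-1-one (2.2 equiv)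
Product: 8 hexa-O-benzyl-3',3'''-biapigenin (5,7,4',5'',7'',4'''-hexakis(benzyloxy)-3',3'''-biflavone), via bis(1,3-diketone) 7 (not isolated)
Conditions: KN(SiMe3)2 (4.5 equiv), THF, −78 → 25 °C; then DMF, 100 °C
Reagents that add atoms: none
Why: The potassium enolate of 3 condenses with both ester groups of 6 (crossed Claisen condensation; the aroate has no α-hydrogen and the di-ortho-substituted ketone does not self-condense), and the dipotassium bis(1,3-diketonate) 7 then cyclises on heating in DMF: the enolate oxygen on the ring-B side (future O1) adds to the fluorine-bearing ring-A carbon ortho to the other carbonyl (future C8a) and fluoride leaves from the Meisenheimer-type adduct (SNAr). The closest known reaction types are the Claisen condensation of aryl methyl ketones with aroates and the base-mediated cyclisation of 1-(2-fluoroaryl)-1,3-diketones to chromones and flavones. Each ring C closes as a γ-pyrone by 6-endo-trig addition–elimination through the C8a=C4a bond that is conjugated with C4=O, so that four bonds (two C2–C3, two O1–C8a) and two rings form in one flask from three simple pieces. No stereocentre is formed, since the product is planar; the two C2 centres are set in step 6. The step needs C- over O-acylation (secured by the ester electrophile and the stable chelated diketonate), closure at C8a only (the single fluorine is the only leaving group ortho to the carbonyl, the other ortho position carries OBn, and the two benzyloxy groups are meta to C8a and so do not deactivate it), and no attack of the liberated methoxide at C8a (every fluoroarene in the flask is an anionic enolate or diketonate that repels external anions, whereas the tethered oxygen is held next to C8a). Unlike a flavanone, whose ring C opens to the chalcone under base, the pyrone product is stable to the conditions, which is why the ring is closed at this oxidation level.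

Step 6
Reactants: 8 hexa-O-benzyl-3',3'''-biapigenin
Product: 10 hexa-O-benzyl-(2S,2''S)-3',3'''-binaringenin, via bis(flavan-4-ol) 9 (not isolated)
Conditions: H2 (100 bar), Ru(cod)(2-methylallyl)2 (cat.), (R,R)-SINpEt·HBF4 [1,3-bis((R)-1-(1-naphthyl)ethyl)imidazolinium tetrafluoroborate] (cat.), KOt-Bu (cat.), toluene, 25–40 °C; then Dess–Martin periodinane, CH2Cl2, 0–25 °C
Reagents that add atoms: none
Why: Ru–NHC-catalysed asymmetric hydrogenation, a known dearomatising reduction of flavones and chromones, should add H2 across C2=C3 of each γ-pyrone ring from the face dictated by the chiral NHC ligands on ruthenium (catalyst control sets both C2 centres as S, the remote units reacting independently so that mismatched events end mainly in the separable meso diastereomer), and the Dess–Martin oxidation returns over-reduced C4 carbinols to the ketone under non-basic conditions without enolisation at C3 or opening of ring C.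

Step 7
Reactants: 10 hexa-O-benzyl-(2S,2''S)-3',3'''-binaringenin
Product: 11 (2S,2''S)-3',3'''-binaringenin
Conditions: H2 (1 atm), 10% Pd/C, EtOAc/MeOH, 25 °C
Reagents that add atoms: none
Why: Hydrogenolysis of the six aryl benzyl ethers over Pd under neutral conditions should be faster than cleavage of the cyclic benzylic C2–O1 ether or reduction of the C4 ketone, and the absence of base keeps the C2 stereocentres from racemising through ring opening to the chalcone.

**Compound list**

1 | 5-fluororesorcinol (5-fluorobenzene-1,3-diol) | Oc1cc(O)cc(F)c1 | starting material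
2 | 1-(2-fluoro-4,6-dihydroxyphenyl)ethan-1-one | CC(=O)c1c(O)cc(O)cc1F | intermediate
3 | 1-[2,4-bis(benzyloxy)-6-fluorophenyl]ethan-1-one | CC(=O)c1c(OCc2ccccc2)cc(OCc2ccccc2)cc1F | intermediate
4 | methyl 3-bromo-4-hydroxybenzoate | COC(=O)c1ccc(O)c(Br)c1 | starting material
5 | methyl 4-(benzyloxy)-3-bromobenzoate | COC(=O)c1ccc(OCc2ccccc2)c(Br)c1 | intermediate
6 | dimethyl 6,6'-bis(benzyloxy)-[1,1'-biphenyl]-3,3'-dicarboxylate | COC(=O)c1ccc(OCc2ccccc2)c(-c2cc(C(=O)OC)ccc2OCc2ccccc2)c1 | intermediate
7 | 1,1'-[6,6'-bis(benzyloxy)biphenyl-3,3'-diyl]bis{3-[2,4-bis(benzyloxy)-6-fluorophenyl]propane-1,3-dione}, the bis(1,3-diketone), drawn as the diketo tautomer | O=C(CC(=O)c1ccc(OCc2ccccc2)c(-c2cc(C(=O)CC(=O)c3c(F)cc(OCc4ccccc4)cc3OCc3ccccc3)ccc2OCc2ccccc2)c1)c1c(F)cc(OCc2ccccc2)cc1OCc1ccccc1 | intermediate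
8 | 5,7,4',5'',7'',4'''-hexakis(benzyloxy)-3',3'''-biflavone (hexa-O-benzyl-3',3'''-biapigenin) | O=c1cc(-c2ccc(OCc3ccccc3)c(-c3cc(-c4cc(=O)c5c(OCc6ccccc6)cc(OCc6ccccc6)cc5o4)ccc3OCc3ccccc3)c2)oc2cc(OCc3ccccc3)cc(OCc3ccccc3)c12 | intermediate
9 | (2S,2''S)-5,7,4',5'',7'',4'''-hexakis(benzyloxy)-3',3'''-biflavan-4,4''-diol, mixture of C4 and C4'' epimers | OC1C[C@@H](c2ccc(OCc3ccccc3)c(-c3cc([C@@H]4CC(O)c5c(OCc6ccccc6)cc(OCc6ccccc6)cc5O4)ccc3OCc3ccccc3)c2)Oc2cc(OCc3ccccc3)cc(OCc3ccccc3)c21 | intermediate
10 | (2S,2''S)-5,7,4',5'',7'',4'''-hexakis(benzyloxy)-3',3'''-biflavanone (hexa-O-benzyl-3',3'''-binaringenin) | O=C1C[C@@H](c2ccc(OCc3ccccc3)c(-c3cc([C@@H]4CC(=O)c5c(OCc6ccccc6)cc(OCc6ccccc6)cc5O4)ccc3OCc3ccccc3)c2)Oc2cc(OCc3ccccc3)cc(OCc3ccccc3)c21 | intermediate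
11 | (2S,2''S)-3',3'''-binaringenin | O=C1C[C@@H](c2ccc(O)c(-c3cc([C@@H]4CC(=O)c5c(O)cc(O)cc5O4)ccc3O)c2)Oc2cc(O)cc(O)c21 | target

**Step count and risks**

Total step count: 7. Longest linear sequence: 5 steps (4 → 5 → 6 → 8 → 10 → 11; the branch from 1 through 2 and 3 to 8, 10 and 11 is equally long).

Steps most likely to fail:

Step 6. What may go wrong: poor facial selectivity on one of the two flavone units, stalling after one unit because the peri 5-benzyloxy groups slow the reduction, or competing hydrogenation of benzyl rings at high pressure. In the fallback the stereocentres are set before ring closure. Setting out from 3 and 6, the Claisen condensation is run with LiN(SiMe3)2 in THF at −78 to 25 °C and quenched cold, so that bis(1,3-diketone) 7 is isolated. Noyori–Ikariya transfer hydrogenation with RuCl(p-cymene)[(S,S)-TsDPEN] in HCO2H/Et3N should then reduce only the ring-B-side carbonyls, because the ring-A-side carbonyls are flanked by F and OBn, and give (3S,3'S)-bis(β-hydroxy ketone) F1 with the same facial preference as for acetophenone. Slow addition of KN(SiMe3)2 (2.0 equiv) to a dilute THF solution at −40 °C should close both rings by alkoxide SNAr at C8a with retention at C2, since the C2–O bond is not touched, and the route is rejoined at 10.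

Step 5. What may go wrong: attack of the liberated methoxide at C8a, or a two-fold condensation that stalls on the electron-rich aroate and leaves half-reacted material. The fallback is an alkoxide-free, stepwise assembly. Setting out from 6, saponification (LiOH, THF/H2O) gives 6,6'-bis(benzyloxy)biphenyl-3,3'-dicarboxylic acid F2, and (COCl)2 with catalytic DMF gives 6,6'-bis(benzyloxy)biphenyl-3,3'-dicarbonyl dichloride F3. C-acylation of the lithium enolate of 3 (LiN(SiMe3)2, THF, −78 °C) gives 7, which is isolated and cyclised with Cs2CO3 in DMF at 100 °C; the route is rejoined at 8.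

Step 7. What may go wrong: over-reduction during the six-fold hydrogenolysis (hydrogenolytic opening of the benzylic C2–O1 bonds or reduction of C4=O), or incomplete debenzylation. In the fallback the benzyl groups are removed without hydrogen, with BCl3 and pentamethylbenzene as cation scavenger in CH2Cl2 at −78 °C, setting out from 10 and arriving directly at 11; no new compound arises on this way (F0).

**Further compounds**

F1 | step 6 | (3S,3'S)-3,3'-[6,6'-bis(benzyloxy)biphenyl-3,3'-diyl]bis{1-[2,4-bis(benzyloxy)-6-fluorophenyl]-3-hydroxypropan-1-one} | O=C(C[C@H](O)c1ccc(OCc2ccccc2)c(-c2cc([C@@H](O)CC(=O)c3c(F)cc(OCc4ccccc4)cc3OCc3ccccc3)ccc2OCc2ccccc2)c1)c1c(F)cc(OCc2ccccc2)cc1OCc1ccccc1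
F2 | step 5 | 6,6'-bis(benzyloxy)biphenyl-3,3'-dicarboxylic acid | OC(=O)c1ccc(OCc2ccccc2)c(-c2cc(C(=O)O)ccc2OCc2ccccc2)c1
F3 | step 5 | 6,6'-bis(benzyloxy)biphenyl-3,3'-dicarbonyl dichloride | ClC(=O)c1ccc(OCc2ccccc2)c(-c2cc(C(=O)Cl)ccc2OCc2ccccc2)c1
F0 | step 7 | none | none
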